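Each oxolane arm is disconnected at C3'–C4' and O1'–C2'. C3' lies alpha to C2' and C4' alpha to C5', both of carbonyl oxidation level, and the ring A oxygens O5 and O7 flank the C6 and C8 arms. Each C2'=C3' pair can therefore be stored as a 4H-chromene enol ether whose Ca aryl group covers one face. One Mn(OAc)3 operation joins a beta-keto ester to both enol ethers of bis(2,4-diaryl-4H-chromene) 12, forming four bonds and two cis-fused dihydrofuran ketal rings. Alkene saturation, ester-to-aroyl exchange, reductive ketal opening and hydrogenolysis finish the synthesis.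

Key step: step 9

Assumption: benzyl ethers 5 and 13 are purchased, and the 3-hydroxy group of the flavan is carried unprotected, because no step of the route attacks a hindered secondary alcohol.

Step 1
Reactants: 1 (+)-afzelechin; 2 ethyl propiolate
Product: 3 afzelechin 6,8-bis-coumarin (lactone rings O5–C(=O)–CH=CH–C6 and O7–C(=O)–CH=CH–C8; 3-OH and 4'-OH free)
Conditions: 2 (2.5 equiv), Pd(OAc)2 (5 mol %), CF3CO2H/CH2Cl2, 0 °C to rt; aq. NaHCO3
Reagents that add atoms: none
Why: Pechmann-type coumarin annulation (acid- and Pd(OAc)2-promoted hydroarylation of the alkynoate, then lactonisation): ring A reacts far faster than ring B, the C8 arm can lactonise only onto O7 and then leaves O5 as the sole partner of the C6 arm, so the 6,8-bis-lactone should be the main product, while any C6-on-O7 closure strands the C8 acrylate and is removed as a phenolic ester; no stereocentre is touched.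

Step 2
Reactants: 3 afzelechin 6,8-bis-coumarin
Product: 4 4'-O-benzyl bis-coumarin
Conditions: BnBr, K2CO3, DMF, rt
Reagents that add atoms: benzyl bromide, BrCc1ccccc1
Why: Williamson ether synthesis: K2CO3 deprotonates only the phenol, so the 4'-oxygen is benzylated while the lactones (which mask O5 and O7) and the secondary 3-hydroxy group are untouched.

Step 3
Reactants: 4 4'-O-benzyl bis-coumarin; 5 4-(benzyloxy)phenylboronic acid
Product: 6 bis(4-aryl-3,4-dihydrocoumarin) with both Ca (S)
Conditions: 5 (6 equiv), Rh(acac)(C2H4)2 (6 mol %), (S)-SEGPHOS (6.6 mol %), dioxane/H2O (10:1), 60 °C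
Reagents that add atoms: none
Why: Rhodium-catalysed asymmetric conjugate arylation (Hayashi–Miyaura reaction) of both electron-poor coumarin units: the aryl–rhodium species bound to the chiral bisphosphine adds to C4 of each pyranone under catalyst control, and the (S)-ligand is chosen, by analogy with simple coumarins, to set both Ca centres (S), the remote flavan centres having little influence.

Step 4
Reactants: 6 bis(4-aryl-3,4-dihydrocoumarin)
Product: 7 bis(N-methoxy-N-methylamide) with free 3-, 5- and 7-OH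
Conditions: MeNH(OMe)·HCl, AlMe3, CH2Cl2, 0 °C to rt; aq. potassium sodium tartrate
Reagents that add atoms: N,O-dimethylhydroxylamine hydrochloride, CNOC.Cl
Why: Aluminium-amide aminolysis of the aryl lactones (N-methoxy-N-methylamide formation) opens both rings, frees O5–H and O7–H and cannot affect Ca, which is not enolisable.

Step 5
Reactants: 8 4-bromoresorcinol
Product: 9 2,4-bis(benzyloxy)-1-bromobenzene
Conditions: BnBr, K2CO3, acetone, reflux
Reagents that add atoms: benzyl bromide, BrCc1ccccc1
Why: Williamson ether synthesis on both phenols of the aryl bromide.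

Step 6
Reactants: 7 bis(N-methoxy-N-methylamide); 9 2,4-bis(benzyloxy)-1-bromobenzene
Product: 11 bis(1,3,3-triarylpropan-1-one) triol, via 2,4-bis(benzyloxy)phenyllithium 10 (not isolated)
Conditions: 9 (6.5 equiv), n-BuLi, THF, −78 °C; then 7, −78 to 0 °C; aq. NH4Cl
Reagents that add atoms: none
Why: Bromine–lithium exchange followed by aryllithium addition to the N-methoxy-N-methylamides, which stop at the chelated tetrahedral adduct and release the ketones on work-up; the first three equivalents of aryllithium only deprotonate the hydroxy groups, and the alpha carbon is a CH2 group, so enolisation costs no stereocentre.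

Step 7
Reactants: 11 bis(1,3,3-triarylpropan-1-one) triol
Product: 12 ring A fused bis(2,4-diaryl-4H-chromene) with free 3-OH
Conditions: PPTS (cat.), toluene, 90 °C, slow azeotropic removal of water, argon
Reagents that add atoms: none
Why: Acid-catalysed hemiketalisation and dehydration give the conjugated 2-aryl enol ethers (4H-chromene formation); ring closure stays reversible while water is present and the C8 arm can reach only O7, so slow removal of water should funnel the material to the one doubly closed isomer with the C6 arm on O5, and the Ca centres are not involved.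

Step 8
Reactants: 13 4'-(benzyloxy)acetophenone
Product: 14 methyl 3-[4-(benzyloxy)phenyl]-3-oxopropanoate
Conditions: NaH, (MeO)2CO, THF, reflux; aq. HCl
Reagents that add atoms: dimethyl carbonate, COC(=O)OC
Why: Crossed Claisen condensation of the ketone enolate with dimethyl carbonate, driven by deprotonation of the beta-keto ester formed.

Step 9
Reactants: 12 ring A fused bis(2,4-diaryl-4H-chromene); 14 methyl 3-[4-(benzyloxy)phenyl]-3-oxopropanoate
Product: 15 bis(furo[2,3-b]chromene ketal) with C4'=C5' and a methyl ester on C4' in each arm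
Conditions: 14 (3 equiv), Mn(OAc)3·2H2O (5 equiv), KOAc (4 equiv), AcOH, 40 °C, argon
Reagents that add atoms: none
Why: Mn(OAc)3 forms the manganese enolate of 14 and oxidises it in the inner sphere to an electrophilic radical at the future C4', which adds to the nucleophilic enol ether carbon C3' of each chromene and leaves a C2' radical stabilised by the ring oxygen and the 2,4-bis(benzyloxy)phenyl group. A second equivalent of trivalent manganese oxidises that radical to the oxocarbenium ion, which the enolic ketone oxygen captures. The closest known reaction type is the Mn(OAc)3- or (NH4)2Ce(NO3)6-mediated oxidative (3+2) annulation of 1,3-dicarbonyl compounds with cyclic enol ethers to fused dihydrofuran acetals. Each dihydrofuran ring closes by 5-exo-trig attack of the ketone oxygen on C2', and the short tether allows only cis fusion to the pyran ring, which sets C2'. C3' is set by radical attack anti to the pseudo-axial Ca aryl group of the 4H-chromene. The step needs the keto ester to be oxidised before the electron-rich chromene loses an electron or its doubly benzylic Ca–H, and needs closure through the ketone oxygen only; fast inner-sphere oxidation of the bound dicarbonyl, the acetate buffer (which also keeps the ketal from eliminating to a furan) and the poor nucleophilicity of the ester carbonyl oxygen are relied on for this.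

Step 10
Reactants: 15 bis(furo[2,3-b]chromene ketal)
Product: 16 tetrahydro bis-ester with C3'–H, C4'–H and C5'–H all on the convex face
Conditions: H2 (4 bar), Pd/C (10 %), pyridine (0.5 equiv), EtOAc/THF, rt
Reagents that add atoms: none
Why: Heterogeneous syn hydrogenation of the enol ether double bond from the convex face of the cis-fused bicycle (the face of C3'–H), which places the C4' ester and the C5' aryl group cis to the C3'–Ca bond; the nitrogen base suppresses hydrogenolysis of aryl benzyl ethers on Pd/C.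

Step 11
Reactants: 16 tetrahydro bis-ester
Product: 17 C4'-epimerised bis-ester with each ester trans to both ring neighbours
Conditions: NaOMe (cat.), MeOH/THF, 40 °C
Reagents that add atoms: none
Why: Base-mediated epimerisation through the ester enolate moves the C4' ester from the concave face to the thermodynamically preferred position trans to the C3' and C5' substituents; C5' is not acidic and keeps its configuration.

Step 12
Reactants: 17 C4'-epimerised bis-ester
Product: 18 bis(N-methoxy-N-methylamide) ketal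
Conditions: MeNH(OMe)·HCl, i-PrMgCl, THF, −20 °C to rt
Reagents that add atoms: N,O-dimethylhydroxylamine hydrochloride, CNOC.Cl
Why: Aminolysis of the methyl esters by the chloromagnesium amide of N,O-dimethylhydroxylamine (N-methoxy-N-methylamide formation); the basic, weakly Lewis-acidic medium spares the ketals, and C4' already has its thermodynamic configuration.

Step 13
Reactants: 18 bis(N-methoxy-N-methylamide) ketal; 9 2,4-bis(benzyloxy)-1-bromobenzene
Product: 20 bis(2,4-bis(benzyloxy)phenyl ketone) ketal, via 2,4-bis(benzyloxy)phenylmagnesium bromide 19 (not isolated)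
Conditions: 9 (5 equiv), Mg turnings, LiCl, THF, rt; then 18, 0 °C to rt; aq. NH4Cl
Reagents that add atoms: none
Why: Magnesium insertion into the aryl bromide followed by Grignard addition to the N-methoxy-N-methylamides (Weinreb ketone synthesis), which stops at the chelated magnesium adduct and gives the aryl ketones on work-up; the Grignard reagent is preferred here to an aryllithium because C4' carries an acidic hydrogen beta to the ring oxygen, so the less basic nucleophile keeps enolisation and ring-opening elimination down, while one equivalent deprotonates the 3-hydroxy group and the ketals keep O5 and O7 masked.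

Step 14
Reactants: 20 bis(2,4-bis(benzyloxy)phenyl ketone) ketal
Product: 21 tridecabenzyl ether of the target with free 3-, 5- and 7-OH
Conditions: Et3SiH, BF3·OEt2, CH2Cl2, −78 to −40 °C; aq. NaHCO3 (any aryl O–SiEt3 is cleaved on work-up)
Reagents that add atoms: none
Why: Ionic reduction of the mixed aryl alkyl ketals: BF3 assists loss of the better leaving group, the ring A phenoxide (O5, O7), to give the five-membered 2-aryl oxocarbenium ion, and Et3SiH delivers hydride to C2' anti to the bulky C3' substituent and the departing phenoxide, which gives the 2',3'-cis oxolane; the low temperature spares the aryl ketones and the benzylic C5'–O1' bond.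

Step 15
Reactants: 21 tridecabenzyl ether of the target
Product: 22 CNP0225367.3
Conditions: H2 (1 atm), Pd(OH)2/C, THF/MeOH, rt
Reagents that add atoms: none
Why: Hydrogenolysis of the thirteen benzyl ethers under neutral conditions at low pressure; the cyclic benzylic ethers (C2, C2', C5') and the deactivated 2,4-dihydroxyaryl ketones should be retained, as in routine debenzylation of flavan-3-ols.

Compound list
1 | (+)-afzelechin, (2R,3S)-2-(4-hydroxyphenyl)chromane-3,5,7-triol | O[C@H]1Cc2c(O)cc(O)cc2O[C@@H]1c1ccc(O)cc1 | starting material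
2 | ethyl propiolate | C#CC(=O)OCC | starting material
3 | afzelechin 6,8-bis-coumarin: (2R,3S)-flavan-3-ol whose ring A carries two fused 2-pyranone rings (O5–C(=O)–CH=CH–C6 and O7–C(=O)–CH=CH–C8); 3-OH and 4'-OH free | O[C@H]1Cc2c3OC(=O)C=Cc3c4OC(=O)C=Cc4c2O[C@@H]1c1ccc(O)cc1 | intermediate
4 | 4'-O-benzyl ether of bis-coumarin 3 | O[C@H]1Cc2c3OC(=O)C=Cc3c4OC(=O)C=Cc4c2O[C@@H]1c1ccc(OCc2ccccc2)cc1 | intermediate
5 | 4-(benzyloxy)phenylboronic acid | OB(O)c1ccc(OCc2ccccc2)cc1 | starting material
6 | bis(4-aryl-3,4-dihydrocoumarin): 4 with a 4-(benzyloxy)phenyl group added to each lactone C4 (= Ca), both Ca (S) | O[C@H]1Cc2c3OC(=O)C[C@@H](c5ccc(OCc6ccccc6)cc5)c3c4OC(=O)C[C@@H](c5ccc(OCc6ccccc6)cc5)c4c2O[C@@H]1c1ccc(OCc2ccccc2)cc1 | intermediate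
7 | bis(N-methoxy-N-methylamide): 4'-O-benzylafzelechin with an (S)-CH[4-(benzyloxy)phenyl]CH2C(=O)N(OMe)Me arm on C6 and on C8; 3-, 5-, 7-OH free | O[C@H]1Cc2c(O)c([C@H](c5ccc(OCc6ccccc6)cc5)CC(=O)N(C)OC)c(O)c([C@H](c5ccc(OCc6ccccc6)cc5)CC(=O)N(C)OC)c2O[C@@H]1c1ccc(OCc2ccccc2)cc1 | intermediate
8 | 4-bromoresorcinol | Oc1ccc(Br)c(O)c1 | starting material
9 | 2,4-bis(benzyloxy)-1-bromobenzene | Brc1ccc(OCc2ccccc2)cc1OCc1ccccc1 | intermediate
10 | 2,4-bis(benzyloxy)phenyllithium | [Li]c1ccc(OCc2ccccc2)cc1OCc1ccccc1 | intermediate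
11 | bis(1,3,3-triarylpropan-1-one) triol: 4'-O-benzylafzelechin with an (S)-CH[4-(benzyloxy)phenyl]CH2C(=O)[2,4-bis(benzyloxy)phenyl] arm on C6 and on C8; 3-, 5-, 7-OH free | O[C@H]1Cc2c(O)c([C@H](c5ccc(OCc6ccccc6)cc5)CC(=O)c5ccc(OCc6ccccc6)cc5OCc5ccccc5)c(O)c([C@H](c5ccc(OCc6ccccc6)cc5)CC(=O)c5ccc(OCc6ccccc6)cc5OCc5ccccc5)c2O[C@@H]1c1ccc(OCc2ccccc2)cc1 | intermediate
12 | ring A fused bis(2,4-diaryl-4H-chromene): chromene rings O5–C2'(Ar)=C3'H–Ca(H)(Ar')–C6 and O7–C2'(Ar)=C3'H–Ca(H)(Ar')–C8, Ar = 2,4-bis(benzyloxy)phenyl, Ar' = 4-(benzyloxy)phenyl, both Ca (S); 3-OH free, 4'-O-benzyl | O[C@H]1Cc2c3OC(c8ccc(OCc9ccccc9)cc8OCc9ccccc9)=C[C@@H](c7ccc(OCc9ccccc9)cc7)c3c4OC(c8ccc(OCc9ccccc9)cc8OCc9ccccc9)=C[C@@H](c7ccc(OCc9ccccc9)cc7)c4c2O[C@@H]1c7ccc(OCc9ccccc9)cc7 | intermediate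
13 | 4'-(benzyloxy)acetophenone | CC(=O)c1ccc(OCc2ccccc2)cc1 | starting material
14 | methyl 3-[4-(benzyloxy)phenyl]-3-oxopropanoate | COC(=O)CC(=O)c1ccc(OCc2ccccc2)cc1 | intermediate
15 | bis(furo[2,3-b]chromene ketal): each chromene of 12 carries a cis-fused 2,3-dihydrofuran (O1'–C2' ketal, C3'–C4' bond anti to the Ca aryl group, C4'=C5' with CO2Me on C4' and 4-(benzyloxy)phenyl on C5') | O[C@H]1Cc2c3O[C@]5(c8ccc(OCc9ccccc9)cc8OCc9ccccc9)OC(c7ccc(OCc9ccccc9)cc7)=C(C(=O)OC)[C@@H]5[C@@H](c7ccc(OCc9ccccc9)cc7)c3c4O[C@]5(c8ccc(OCc9ccccc9)cc8OCc9ccccc9)OC(c7ccc(OCc9ccccc9)cc7)=C(C(=O)OC)[C@@H]5[C@@H](c7ccc(OCc9ccccc9)cc7)c4c2O[C@@H]1c7ccc(OCc9ccccc9)cc7 | intermediate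
16 | tetrahydro bis-ester: 15 with both C4'=C5' bonds saturated, the C4' ester and the C5' aryl group cis to the C3'–Ca bond | O[C@H]1Cc2c3O[C@]5(c8ccc(OCc9ccccc9)cc8OCc9ccccc9)O[C@H](c7ccc(OCc9ccccc9)cc7)[C@H](C(=O)OC)[C@@H]5[C@@H](c7ccc(OCc9ccccc9)cc7)c3c4O[C@]5(c8ccc(OCc9ccccc9)cc8OCc9ccccc9)O[C@H](c7ccc(OCc9ccccc9)cc7)[C@H](C(=O)OC)[C@@H]5[C@@H](c7ccc(OCc9ccccc9)cc7)c4c2O[C@@H]1c7ccc(OCc9ccccc9)cc7 | intermediate
17 | C4'-epimerised bis-ester: as 16 but each C4' ester trans to the C3' and C5' substituents | O[C@H]1Cc2c3O[C@]5(c8ccc(OCc9ccccc9)cc8OCc9ccccc9)O[C@H](c7ccc(OCc9ccccc9)cc7)[C@@H](C(=O)OC)[C@@H]5[C@@H](c7ccc(OCc9ccccc9)cc7)c3c4O[C@]5(c8ccc(OCc9ccccc9)cc8OCc9ccccc9)O[C@H](c7ccc(OCc9ccccc9)cc7)[C@@H](C(=O)OC)[C@@H]5[C@@H](c7ccc(OCc9ccccc9)cc7)c4c2O[C@@H]1c7ccc(OCc9ccccc9)cc7 | intermediate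
18 | bis(N-methoxy-N-methylamide) ketal: 17 with each CO2Me replaced by C(=O)N(OMe)Me | O[C@H]1Cc2c3O[C@]5(c8ccc(OCc9ccccc9)cc8OCc9ccccc9)O[C@H](c7ccc(OCc9ccccc9)cc7)[C@@H](C(=O)N(C)OC)[C@@H]5[C@@H](c7ccc(OCc9ccccc9)cc7)c3c4O[C@]5(c8ccc(OCc9ccccc9)cc8OCc9ccccc9)O[C@H](c7ccc(OCc9ccccc9)cc7)[C@@H](C(=O)N(C)OC)[C@@H]5[C@@H](c7ccc(OCc9ccccc9)cc7)c4c2O[C@@H]1c7ccc(OCc9ccccc9)cc7 | intermediate
19 | 2,4-bis(benzyloxy)phenylmagnesium bromide | Br[Mg]c1ccc(OCc2ccccc2)cc1OCc1ccccc1 | intermediate
20 | bis(aryl ketone) ketal: 17 with each CO2Me replaced by a 2,4-bis(benzyloxy)benzoyl group | O[C@H]1Cc2c3O[C@]5(c8ccc(OCc9ccccc9)cc8OCc9ccccc9)O[C@H](c7ccc(OCc9ccccc9)cc7)[C@@H](C(=O)c8ccc(OCc9ccccc9)cc8OCc9ccccc9)[C@@H]5[C@@H](c7ccc(OCc9ccccc9)cc7)c3c4O[C@]5(c8ccc(OCc9ccccc9)cc8OCc9ccccc9)O[C@H](c7ccc(OCc9ccccc9)cc7)[C@@H](C(=O)c8ccc(OCc9ccccc9)cc8OCc9ccccc9)[C@@H]5[C@@H](c7ccc(OCc9ccccc9)cc7)c4c2O[C@@H]1c7ccc(OCc9ccccc9)cc7 | intermediate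
21 | tridecabenzyl ether of the target: both ketals opened to oxolanes (2',3'-cis, 3',4'-trans, 4',5'-trans) with free O5–H, O7–H and 3-OH; all other phenols benzylated | O[C@H]1Cc2c(O)c([C@H](c4ccc(OCc5ccccc5)cc4)[C@H]3[C@H](C(=O)c4ccc(OCc5ccccc5)cc4OCc4ccccc4)[C@@H](c4ccc(OCc5ccccc5)cc4)O[C@H]3c4ccc(OCc5ccccc5)cc4OCc4ccccc4)c(O)c([C@H](c4ccc(OCc5ccccc5)cc4)[C@H]3[C@H](C(=O)c4ccc(OCc5ccccc5)cc4OCc4ccccc4)[C@@H](c4ccc(OCc5ccccc5)cc4)O[C@H]3c4ccc(OCc5ccccc5)cc4OCc4ccccc4)c2O[C@@H]1c1ccc(OCc2ccccc2)cc1 | intermediate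
22 | CNP0225367.3 | O=C(c1ccc(O)cc1O)[C@H]1[C@H]([C@@H](c2ccc(O)cc2)c2c(O)c3c(c([C@H](c4ccc(O)cc4)[C@H]4[C@H](C(=O)c5ccc(O)cc5O)[C@@H](c5ccc(O)cc5)O[C@H]4c4ccc(O)cc4O)c2O)O[C@H](c2ccc(O)cc2)[C@@H](O)C3)[C@H](c2ccc(O)cc2O)O[C@@H]1c1ccc(O)cc1 | target

Total step count: 15. Longest linear sequence: 13 steps (steps 1–4, 6, 7 and 9–15, from 1 to 22).

Steps most likely to fail

Risk at step 9. The electron-rich chromene may itself be oxidised (electron loss or hydride loss at the doubly benzylic Ca–H, leading to a chromenylium ion), or the enol ether may be opened by acid, before the radical adds. The fallback makes the same two bonds by metal-carbenoid instead of radical chemistry. It sets out from 14 and 12: diazo transfer to 14 (4-acetamidobenzenesulfonyl azide, Et3N, MeCN; Regitz diazo transfer) should give methyl 3-[4-(benzyloxy)phenyl]-2-diazo-3-oxopropanoate F1. Slow addition of F1 to 12 with Rh2(OAc)4 in CH2Cl2, the known formal (3+2) cycloaddition of 2-diazo-1,3-dicarbonyl compounds with enol ethers, should give 15, where the route is rejoined.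

Risk at step 10. Hydrogenolysis of aryl benzyl ethers may compete with the slow saturation of the hindered tetrasubstituted alkene, and the angular aryl group on C2' may weaken the facial preference. The fallback is a dissolving-metal conjugate reduction: Mg turnings in MeOH/THF at rt reduce beta-aryl acrylates by electron transfer, leave benzyl ethers intact and equilibrate the ester position under the Mg(OMe)2 formed. It sets out from 15 and comes back at 17 directly; no new compound is made (F0).

Risk at step 1. The second annulation on the deactivated mono-coumarin may stall, lactonisation of the C6 arm onto O7 would strand the C8 arm, and the strongly acidic medium may epimerise C2 of the flavan. The fallback installs both carbon arms before any ring is closed. It sets out from 1: Vilsmeier–Haack formylation (POCl3, DMF, then aqueous NaOAc) should give 6,8-diformylafzelechin F2, and Wittig olefination with methyl (triphenylphosphoranylidene)acetate in toluene should give the bis-(E)-acrylate F3. Irradiation at 350 nm isomerises both alkenes to the Z-acrylates, which lactonise onto the neighbouring phenols to give 3, where the route is rejoined; material closed at C6/O7 would be saponified and recycled.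

Further compounds
F1 | step 9 | methyl 3-[4-(benzyloxy)phenyl]-2-diazo-3-oxopropanoate | COC(=O)C(=[N+]=[N-])C(=O)c1ccc(OCc2ccccc2)cc1
F0 | step 10 | none | none
F2 | step 1 | 6,8-diformylafzelechin, (2R,3S)-3,5,7-trihydroxy-2-(4-hydroxyphenyl)chromane-6,8-dicarbaldehyde | O[C@H]1Cc2c(O)c(C=O)c(O)c(C=O)c2O[C@@H]1c1ccc(O)cc1
F3 | step 1 | dimethyl (2E,2'E)-3,3'-[(2R,3S)-3,5,7-trihydroxy-2-(4-hydroxyphenyl)chromane-6,8-diyl]diacrylate | O[C@H]1Cc2c(O)c(/C=C/C(=O)OC)c(O)c(/C=C/C(=O)OC)c2O[C@@H]1c1ccc(O)cc1
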